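**Retrosynthetic overview**
- The strategy rests on ring A, a pentasubstituted benzene with OMe at C1, H at C2, the only free OH at C3, the CH2C(=O)Ar chain at C4, OMe at C5 and prenyl at C6.
- Ring A is cut at C2–C3, C3–C4 and C5–C6 by a Danheiser benzannulation. 3-Methoxy-2-prenylcyclobutenone supplies C1, C2, C3 and C6; a methyl ynol ether supplies C4 and C5 with the side chain as a silylated benzylic carbinol.
- The cyclobutenone comes from the (2+2) adduct of prenylketene and ethoxyacetylene, by hydrolysis to the 1,3-dione enol and O-methylation.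
- The ynol ether comes from γ-addition of titanated methoxyallene to 2,4-bis(methoxymethoxy)benzaldehyde, then silylation.
- Ring B is bought, the four-membered ring is made in step 2, and ring A is closed last in step 8; desilylation, benzylic oxidation and MOM removal finish the route.

Key step: step 8

Assumption: the target has no stereocentre, so every intermediate carrying the benzylic carbinol is racemic and that centre is removed in step 10; 5-methylhex-4-enoic acid and methoxyallene are taken as purchasable.

Step 1
Reactants: 1 5-methylhex-4-enoic acid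
Product: 2 5-methylhex-4-enoyl chloride
Conditions: (COCl)2, cat. DMF, CH2Cl2, 0 °C → rt
Reagents that add atoms: oxalyl chloride, O=C(Cl)C(=O)Cl
Why: Acyl chloride formation through chloroiminium (Vilsmeier-type) activation is fast and anhydrous, so the trisubstituted alkene is not exposed to aqueous acid.

Step 2
Reactants: 2 5-methylhex-4-enoyl chloride; 3 ethoxyacetylene
Product: 5 3-ethoxy-4-(3-methylbut-2-enyl)cyclobut-2-en-1-one (racemic), via prenylketene 4 (not isolated)
Conditions: Et3N, 3 (3 equiv), CH2Cl2, 0 °C → rt, slow addition of 2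
Reagents that add atoms: none
Why: Dehydrochlorination gives aldoketene 4, which is trapped in a thermal ketene–ynol ether (2+2) cycloaddition with its carbonyl carbon bonding to the unsubstituted alkyne carbon; the C4 centre forms racemic and is erased in step 3.

Step 3
Reactants: 5 3-ethoxy-4-(3-methylbut-2-enyl)cyclobut-2-en-1-one
Product: 6 3-hydroxy-2-(3-methylbut-2-enyl)cyclobut-2-en-1-one (enol of 2-prenylcyclobutane-1,3-dione)
Conditions: 1 M HCl, THF, 0 °C → rt
Reagents that add atoms: water, O
Why: Acid hydrolysis of the vinylogous ester (water adds at C3, ethanol leaves) gives the 1,3-dione, which rests as the enol with the prenyl group on the carbon between the two oxygens, so the alkyl group passes from C4 to C2 by tautomerism alone.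

Step 4
Reactants: 6 3-hydroxy-2-(3-methylbut-2-enyl)cyclobut-2-en-1-one
Product: 7 3-methoxy-2-(3-methylbut-2-enyl)cyclobut-2-en-1-one
Conditions: TMSCHN2, MeOH–toluene, 0 °C
Reagents that add atoms: trimethylsilyldiazomethane, C[Si](C)(C)C=[N+]=[N-]
Why: The strongly acidic vinylogous acid protonates the diazoalkane and is O-methylated by the resulting diazonium ion (diazomethane-type methylation); the two oxygens of the enolate are equivalent, so only one enol ether can form.

Step 5
Reactants: 8 2,4-dihydroxybenzaldehyde
Product: 9 2,4-bis(methoxymethoxy)benzaldehyde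
Conditions: MOMCl, i-Pr2NEt, CH2Cl2, 0 → 40 °C
Reagents that add atoms: chloromethyl methyl ether, COCCl
Why: Williamson-type O-alkylation protects both phenols as acetals; excess reagent and gentle heating are needed for the hydrogen-bonded 2-hydroxyl.

Step 6
Reactants: 9 2,4-bis(methoxymethoxy)benzaldehyde; 10 methoxyallene
Product: 13 1-[2,4-bis(methoxymethoxy)phenyl]-4-methoxybut-3-yn-1-ol (racemic), via 1-lithio-1-methoxyallene 11 (not isolated), via titanated methoxyallene 12 (not isolated)
Conditions: n-BuLi, THF, −40 °C; ClTi(Oi-Pr)3, −78 °C; then 9, −78 → −20 °C; aq. NaHCO3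
Reagents that add atoms: none
Why: Lithiation of methoxyallene at C1 and transmetallation give an allenyltitanium that adds to the aldehyde through its γ-carbon in a cyclic SE2′ transition state (homoaldol-type addition of titanated methoxyallene), giving the homopropargylic alcohol with the methyl ynol ether in place; the carbinol centre is racemic and is oxidised away later.

Step 7
Reactants: 13 1-[2,4-bis(methoxymethoxy)phenyl]-4-methoxybut-3-yn-1-ol
Product: 14 tert-butyl{1-[2,4-bis(methoxymethoxy)phenyl]-4-methoxybut-3-ynyloxy}dimethylsilane (racemic)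
Conditions: TBSCl, imidazole, DMF, rt
Reagents that add atoms: tert-butyldimethylsilyl chloride, CC(C)(C)[Si](C)(C)Cl
Why: Imidazole-mediated silylation of the secondary alcohol stays basic throughout, as the acid-sensitive ynol ether requires, and removes the hydroxyl that would otherwise trap ketenes in step 8.

Step 8
Reactants: 7 3-methoxy-2-(3-methylbut-2-enyl)cyclobut-2-en-1-one; 14 tert-butyl{1-[2,4-bis(methoxymethoxy)phenyl]-4-methoxybut-3-ynyloxy}dimethylsilane
Product: 19 2-{2-[2,4-bis(methoxymethoxy)phenyl]-2-(tert-butyldimethylsilyloxy)ethyl}-3,5-dimethoxy-4-(3-methylbut-2-enyl)phenol (racemic), via vinylketene 15 (not isolated), via vinylcyclobutenone 16 (not isolated), via dienylketene 17 (not isolated), via cyclohexadienone 18 (not isolated)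
Conditions: 7 (1.3 equiv), toluene, 110 → 130 °C, sealed tube
Reagents that add atoms: none
Why: Heating opens 7 by 4π electrocyclic cleavage of its C1–C4 bond to the (1-methoxyvinyl)ketene 15, whose ketene C=C adds to the ynol ether in a (2+2) cycloaddition to give the 4-vinylcyclobutenone 16; a second 4π opening gives dienylketene 17, which closes ring A by a thermal 6π electrocyclisation (ketene carbon to the terminal CH2), and cyclohexadienone 18 tautomerises to the phenol. This is the Danheiser benzannulation of a cyclobutenone with an alkoxyalkyne, and the opening of an alkoxy-substituted cyclobutenone has its parallel in the thermal ring expansions of squarate-derived cyclobutenones. The one selectivity needed is the orientation of the (2+2) step: the electrophilic ketene carbonyl carbon bonds to the nucleophilic alkyne carbon remote from the methoxy group, so that this carbon becomes C3–OH beside C4 with the side chain, the alkyne methoxyl ends at C5 and the cyclobutenone methoxyl at C1. Of the two senses of the second ring opening only the one placing the methoxyvinyl group cis to the ketene can cyclise, and the other returns to 16 because the opening is reversible. No stereocentre is created in 19 (the quaternary carbon of 16 is destroyed on opening), and a methyl ynol ether has no hydrogen for a retro-ene loss of alkene at this temperature.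

Step 9
Reactants: 19 2-{2-[2,4-bis(methoxymethoxy)phenyl]-2-(tert-butyldimethylsilyloxy)ethyl}-3,5-dimethoxy-4-(3-methylbut-2-enyl)phenol
Product: 20 2-{2-[2,4-bis(methoxymethoxy)phenyl]-2-hydroxyethyl}-3,5-dimethoxy-4-(3-methylbut-2-enyl)phenol (racemic)
Conditions: TBAF, THF, 0 °C → rt
Reagents that add atoms: none
Why: Fluoride-induced desilylation, driven by the strong Si–F bond, runs under basic conditions, so the electron-rich benzylic carbinol never meets acid and cannot ionise towards the neighbouring phenol.

Step 10
Reactants: 20 2-{2-[2,4-bis(methoxymethoxy)phenyl]-2-hydroxyethyl}-3,5-dimethoxy-4-(3-methylbut-2-enyl)phenol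
Product: 21 1-[2,4-bis(methoxymethoxy)phenyl]-2-[6-hydroxy-2,4-dimethoxy-3-(3-methylbut-2-enyl)phenyl]ethan-1-one
Conditions: MnO2 (activated, excess), CH2Cl2, rt
Reagents that add atoms: none
Why: Activated MnO2 oxidises the benzylic secondary alcohol selectively (benzylic alcohol oxidation) and should leave the prenyl alkene, the MOM acetals and the phenol alone; the only stereocentre of the series is removed here.

Step 11
Reactants: 21 1-[2,4-bis(methoxymethoxy)phenyl]-2-[6-hydroxy-2,4-dimethoxy-3-(3-methylbut-2-enyl)phenyl]ethan-1-one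
Product: 22 licoriphenone [1-(2,4-dihydroxyphenyl)-2-[6-hydroxy-2,4-dimethoxy-3-(3-methylbut-2-enyl)phenyl]ethan-1-one]
Conditions: 2 M HCl, MeOH, rt
Reagents that add atoms: none
Why: Acid-catalysed acetal exchange with methanol (MOM ether cleavage) frees both ring B phenols as dimethoxymethane; at room temperature the prenyl group, which has no free hydroxyl beside it, and the hydrogen-bonded aryl ketone should stay intact.

**Compound list**
1 | 5-methylhex-4-enoic acid | CC(C)=CCCC(=O)O | starting material
2 | 5-methylhex-4-enoyl chloride | CC(C)=CCCC(=O)Cl | intermediate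
3 | ethoxyacetylene | CCOC#C | starting material
4 | 5-methylhexa-1,4-dien-1-one (prenylketene) | CC(C)=CCC=C=O | intermediate
5 | 3-ethoxy-4-(3-methylbut-2-enyl)cyclobut-2-en-1-one (racemic) | CCOC1=CC(=O)C1CC=C(C)C | intermediate
6 | 3-hydroxy-2-(3-methylbut-2-enyl)cyclobut-2-en-1-one | O=C1CC(O)=C1CC=C(C)C | intermediate
7 | 3-methoxy-2-(3-methylbut-2-enyl)cyclobut-2-en-1-one | O=C1CC(OC)=C1CC=C(C)C | intermediate
8 | 2,4-dihydroxybenzaldehyde | O=Cc1ccc(O)cc1O | starting material
9 | 2,4-bis(methoxymethoxy)benzaldehyde | O=Cc1ccc(OCOC)cc1OCOC | intermediate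
10 | methoxyallene (1-methoxypropa-1,2-diene) | COC=C=C | starting material
11 | 1-lithio-1-methoxyallene | [Li]C(OC)=C=C | intermediate
12 | (1-methoxypropa-1,2-dienyl)tris(propan-2-olato)titanium | C=C=C(OC)[Ti](OC(C)C)(OC(C)C)OC(C)C | intermediate
13 | 1-[2,4-bis(methoxymethoxy)phenyl]-4-methoxybut-3-yn-1-ol (racemic) | COC#CCC(O)c1ccc(OCOC)cc1OCOC | intermediate
14 | tert-butyl{1-[2,4-bis(methoxymethoxy)phenyl]-4-methoxybut-3-ynyloxy}dimethylsilane (racemic) | COC#CCC(O[Si](C)(C)C(C)(C)C)c1ccc(OCOC)cc1OCOC | intermediate
15 | 3-methoxy-2-(3-methylbut-2-enyl)buta-1,3-dien-1-one | C=C(OC)C(CC=C(C)C)=C=O | intermediate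
16 | 2-{2-[2,4-bis(methoxymethoxy)phenyl]-2-(tert-butyldimethylsilyloxy)ethyl}-3-methoxy-4-(1-methoxyethenyl)-4-(3-methylbut-2-enyl)cyclobut-2-en-1-one (mixture of diastereomers) | O=C1C(CC(O[Si](C)(C)C(C)(C)C)c2ccc(OCOC)cc2OCOC)=C(OC)C1(CC=C(C)C)C(OC)=C | intermediate
17 | (3E)-2-{2-[2,4-bis(methoxymethoxy)phenyl]-2-(tert-butyldimethylsilyloxy)ethyl}-3,5-dimethoxy-4-(3-methylbut-2-enyl)hexa-1,3,5-trien-1-one (racemic) | O=C=C(CC(O[Si](C)(C)C(C)(C)C)c1ccc(OCOC)cc1OCOC)/C(OC)=C(CC=C(C)C)\C(OC)=C | intermediate
18 | 2-{2-[2,4-bis(methoxymethoxy)phenyl]-2-(tert-butyldimethylsilyloxy)ethyl}-3,5-dimethoxy-4-(3-methylbut-2-enyl)cyclohexa-2,4-dien-1-one (racemic) | O=C1CC(OC)=C(CC=C(C)C)C(OC)=C1CC(O[Si](C)(C)C(C)(C)C)c1ccc(OCOC)cc1OCOC | intermediate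
19 | 2-{2-[2,4-bis(methoxymethoxy)phenyl]-2-(tert-butyldimethylsilyloxy)ethyl}-3,5-dimethoxy-4-(3-methylbut-2-enyl)phenol (racemic) | COc1cc(O)c(CC(O[Si](C)(C)C(C)(C)C)c2ccc(OCOC)cc2OCOC)c(OC)c1CC=C(C)C | intermediate
20 | 2-{2-[2,4-bis(methoxymethoxy)phenyl]-2-hydroxyethyl}-3,5-dimethoxy-4-(3-methylbut-2-enyl)phenol (racemic) | COc1cc(O)c(CC(O)c2ccc(OCOC)cc2OCOC)c(OC)c1CC=C(C)C | intermediate
21 | 1-[2,4-bis(methoxymethoxy)phenyl]-2-[6-hydroxy-2,4-dimethoxy-3-(3-methylbut-2-enyl)phenyl]ethan-1-one | COc1cc(O)c(CC(=O)c2ccc(OCOC)cc2OCOC)c(OC)c1CC=C(C)C | intermediate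
22 | licoriphenone, 1-(2,4-dihydroxyphenyl)-2-[6-hydroxy-2,4-dimethoxy-3-(3-methylbut-2-enyl)phenyl]ethan-1-one | COc1cc(O)c(CC(=O)c2ccc(O)cc2O)c(OC)c1CC=C(C)C | target

**Step count**
Total: 11 steps. Longest linear sequence: 8 steps (steps 1–4, then 8–11); the ynol ether branch is steps 5–7.

**Steps most likely to fail**

Step 8. The 4π opening of the vinylogous-ester cyclobutenone may be slow. At the temperature it then needs, the ynol ether could oligomerise, or the vinylketene could be lost by dimerisation and by acylating the product phenol. The fallback generates the same vinylketene 15 at room temperature by photochemical Wolff rearrangement instead of thermal ring opening. It sets out from acid chloride 2. MeNH(OMe)·HCl and pyridine should give N-methoxy-N,5-dimethylhex-4-enamide F1. Addition of 1-methoxyvinyllithium F2 (from methyl vinyl ether and t-BuLi, THF, −78 → 0 °C) should give 2-methoxy-7-methylocta-1,6-dien-3-one F3. LiN(SiMe3)2 and CF3CO2CH2CF3 should give 1,1,1-trifluoro-5-methoxy-3-(3-methylbut-2-enyl)hex-5-ene-2,4-dione F4. MsN3, Et3N and H2O in MeCN then transfer the diazo group with loss of the trifluoroacetyl group to give 4-diazo-2-methoxy-7-methylocta-1,6-dien-3-one F5. Irradiation of F5 with 14 (300 nm, ClCH2CH2Cl, rt), then warming to 80 °C, should pass through 15, 16, 17 and 18 and come back to the route at phenol 19.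

Step 11. Under acid the ring A hydroxyl may add to the ketone and dehydrate to a 2-arylbenzofuran before both MOM acetals are cleaved. The fallback masks that hydroxyl first and unmasks it with base. It sets out from ketone 21. PivCl, Et3N and DMAP should give 2-{2-[2,4-bis(methoxymethoxy)phenyl]-2-oxoethyl}-3,5-dimethoxy-4-(3-methylbut-2-enyl)phenyl 2,2-dimethylpropanoate F6. The same acid methanolysis, now with no nucleophilic hydroxyl beside the ketone, should give 2-[2-(2,4-dihydroxyphenyl)-2-oxoethyl]-3,5-dimethoxy-4-(3-methylbut-2-enyl)phenyl 2,2-dimethylpropanoate F7. K2CO3 in MeOH at rt removes the ester and comes back to the route at 22.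

Step 6. The metallated allene may attack the aldehyde through its α-carbon and give the allenyl carbinol instead of the ynol ether. The fallback reverses the polarity and makes the same C–C bond by acetylide opening of an epoxide. It sets out from aldehyde 9. Trimethylsulfonium iodide and NaH in DMSO–THF (Corey–Chaykovsky epoxidation) should give 2-[2,4-bis(methoxymethoxy)phenyl]oxirane F8, used crude. Lithium methoxyacetylide F9 (from chloroacetaldehyde dimethyl acetal and 3 equiv LiNEt2, THF, 0 °C) in THF–DMPU without Lewis acid should open F8 at the CH2 carbon and come back to the route at alcohol 13.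

**Further compounds**
F1 | step 8 | N-methoxy-N,5-dimethylhex-4-enamide | CON(C)C(=O)CCC=C(C)C
F2 | step 8 | 1-methoxyvinyllithium | [Li]C(=C)OC
F3 | step 8 | 2-methoxy-7-methylocta-1,6-dien-3-one | C=C(OC)C(=O)CCC=C(C)C
F4 | step 8 | 1,1,1-trifluoro-5-methoxy-3-(3-methylbut-2-enyl)hex-5-ene-2,4-dione (racemic) | C=C(OC)C(=O)C(CC=C(C)C)C(=O)C(F)(F)F
F5 | step 8 | 4-diazo-2-methoxy-7-methylocta-1,6-dien-3-one | C=C(OC)C(=O)C(=[N+]=[N-])CC=C(C)C
F6 | step 11 | 2-{2-[2,4-bis(methoxymethoxy)phenyl]-2-oxoethyl}-3,5-dimethoxy-4-(3-methylbut-2-enyl)phenyl 2,2-dimethylpropanoate | COc1cc(OC(=O)C(C)(C)C)c(CC(=O)c2ccc(OCOC)cc2OCOC)c(OC)c1CC=C(C)C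
F7 | step 11 | 2-[2-(2,4-dihydroxyphenyl)-2-oxoethyl]-3,5-dimethoxy-4-(3-methylbut-2-enyl)phenyl 2,2-dimethylpropanoate | COc1cc(OC(=O)C(C)(C)C)c(CC(=O)c2ccc(O)cc2O)c(OC)c1CC=C(C)C
F8 | step 6 | 2-[2,4-bis(methoxymethoxy)phenyl]oxirane (racemic) | COCOc1ccc(C2CO2)c(OCOC)c1
F9 | step 6 | lithium methoxyacetylide | [Li]C#COC
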